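**Retrosynthetic overview**
1. The target is (5S,9R,10S,13S)-labd-7-ene-15,17-diyl diacetate. Both acetates are installed last on the 15,17-diol, and the C7=C8 bond comes from a 7-hydroxy-8-ethoxycarbonyl unit (C17 at the ester level) by E1cB dehydration.
2. Key disconnection, one annulation: C9–C10 and C7–C8, between a ring A aldehyde (C1–C7, C10, C18–C20; C10 radical by hydrogen-atom transfer to its C1=C10 alkene) and an allenoate that holds C8, C9 and C11–C17; C9, C11–C16 and the C13 centre of the allenoate are those of (S)-citronellol.
3. Enabling feature: in ring B, C8 bears the oxidisable C17 and C9 bears the side chain, so C8–C9–C11 can be an allenoate (C9 central) that becomes an ester dienolate nucleophilic at C8 toward C7=O. C10 is a quaternary carbon of ring A flanked by C5–H and the C4 gem-dimethyl group, so a C10 radical is attacked only anti to the C5 arm.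
4. Stereocentres: C5 by CBS reduction of 2,4,4-trimethylcyclohexenone and chirality transfer in a Johnson–Claisen rearrangement; C10 relayed from C5 in the key step; C9 by α-face hydrogenation of the exocyclic C9=C11 bond left by the allenoate.
5. Ring order: ring A is bought; ring B is closed in the key step by the C7–C8 aldol bond.

Key step: step 8

Remark: skeletal atoms carry labdane numbers (C1–C20, C17 on C8, C20 on C10) in all intermediates, β is the face of ring B that bears C20, and compounds 1 and 6 are taken as commercial.

Step 1
Reactants: 1 2,4,4-trimethylcyclohex-2-en-1-one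
Product: 2 (R)-2,4,4-trimethylcyclohex-2-en-1-ol
Conditions: (S)-2-methyl-CBS-oxazaborolidine (10 mol %), BH3·SMe2, THF, −20 °C; MeOH quench
Reagents that add atoms: none
Why: Corey–Bakshi–Shibata reduction, in which the ketone should bind the catalyst boron with the 2-methylvinyl flank as the large group, so that hydride is delivered to one carbonyl face and sets the C1 carbinol centre as (R).

Step 2
Reactants: 2 (R)-2,4,4-trimethylcyclohex-2-en-1-ol
Product: 4 ethyl [(1S)-2,6,6-trimethylcyclohex-2-en-1-yl]acetate, via ketene acetal 3 (not isolated)
Conditions: CH3C(OEt)3 (6 equiv), EtCO2H (cat.), 140 °C, EtOH distilled off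
Reagents that add atoms: triethyl orthoacetate CC(OCC)(OCC)OCC
Why: Johnson–Claisen rearrangement, in which the suprafacial [3,3] shift of 3 is confined to the ring face that carried the oxygen, so the C1–O configuration is transferred to the new C5–C6 bond (C5 S) while the double bond moves to C1=C10.

Step 3
Reactants: 4 ethyl [(1S)-2,6,6-trimethylcyclohex-2-en-1-yl]acetate
Product: 5 [(1S)-2,6,6-trimethylcyclohex-2-en-1-yl]acetaldehyde
Conditions: i-Bu2AlH (1.1 equiv), CH2Cl2, −78 °C; aq. KNaC4H4O6
Reagents that add atoms: none
Why: Partial ester reduction with i-Bu2AlH at low temperature stops at the aluminium hemiacetal and gives the C7 aldehyde on work-up, and the C5 centre is not α to the carbonyl and cannot epimerise.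

Step 4
Reactants: 6 (S)-citronellol
Product: 7 (S)-citronellyl acetate
Conditions: Ac2O, pyridine, DMAP (cat.), CH2Cl2, 0 °C to rt
Reagents that add atoms: acetic anhydride CC(=O)OC(C)=O
Why: DMAP-catalysed acetylation of the primary alcohol masks O15 through steps 5 to 10 without touching the bought C13 centre.

Step 5
Reactants: 7 (S)-citronellyl acetate
Product: 8 (4S)-6-acetoxy-4-methylhexanoic acid
Conditions: RuCl3·xH2O (2 mol %), NaIO4 (4.1 equiv), MeCN/EtOAc/H2O, rt
Reagents that add atoms: sodium periodate [Na+].[O-]I(=O)(=O)=O; water O
Why: Sharpless oxidative cleavage with RuO4 formed in the flask cuts the trisubstituted alkene to the carboxylic acid (its carboxyl carbon becomes C9) and acetone, leaving the acetate and the C13 centre untouched.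

Step 6
Reactants: 8 (4S)-6-acetoxy-4-methylhexanoic acid
Product: 9 (4S)-6-acetoxy-4-methylhexanoyl chloride
Conditions: (COCl)2, DMF (cat.), CH2Cl2, 0 °C to rt; concentrate
Reagents that add atoms: oxalyl chloride O=C(Cl)C(=O)Cl
Why: Acid chloride formation through Vilsmeier-type activation is mild enough for the acetate and gives the ketene precursor.

Step 7
Reactants: 9 (4S)-6-acetoxy-4-methylhexanoyl chloride
Product: 11 ethyl (6S)-8-acetoxy-6-methylocta-2,3-dienoate, via ketene 10 (not isolated)
Conditions: Ph3P=CHCO2Et (1.0 equiv), Et3N (1.1 equiv), CH2Cl2, 0 °C to rt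
Reagents that add atoms: ethyl (triphenylphosphoranylidene)acetate CCOC(=O)C=P(c1ccccc1)(c1ccccc1)c1ccccc1
Why: Wittig olefination of a ketene, in which Et3N dehydrochlorinates 9 to ketene 10 and the stabilised ylide olefinates its C=O, so the acyl carbon becomes the central allene carbon C9; the allene axis forms unselectively, which is immaterial because step 8 destroys it.

Step 8
Reactants: 5 [(1S)-2,6,6-trimethylcyclohex-2-en-1-yl]acetaldehyde; 11 ethyl (6S)-8-acetoxy-6-methylocta-2,3-dienoate
Product: 14 ethyl 15-acetoxy-7-hydroxylabd-9(11)-en-17-oate (5α-H and 10β-CH3; mixture at C7/C8 and at the C9=C11 bond), via tertiary radical 12 (not isolated), via ester dienolate 13 (not isolated)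
Conditions: Fe(acac)3 (30 mol %), PhSiH3 (2.5 equiv), 11 (2 equiv), EtOH/(CH2OH)2 5:1, 40 °C
Reagents that add atoms: none
Why: Proposed new method: hydrogen-atom transfer from the iron hydride (Fe(acac)3/PhSiH3) to C1 of the C1=C10 alkene of 5 gives the tertiary C10 radical 12, which should add to the central, ester-conjugated carbon C9 of allenoate 11 (the only site that yields an α-ester radical, and an unhindered sp carbon); divalent iron then reduces that radical to dienolate 13, whose α-carbon C8 attacks the C7 aldehyde and forms the C7–C8 bond. The closest known reaction type is the hydrogen-atom-transfer-initiated radical–polar crossover annulation (Giese addition, then aldol cyclisation) of carbonyl-tethered alkenes with enals and enones; new is only the allenoate as acceptor, whose radical addition at the central carbon parallels its known behaviour toward nucleophiles. Ring B closes in a 6-(enolexo)-exo-trig aldol addition. C10 is controlled by the C5 centre: the acceptor can approach the radical equatorially only on the face anti to the C5 side arm, the other face being syn-axial to a C4 methyl group, so C9 ends trans to C6 and C20 axial (trans-decalin); C7 and C8 arise as mixtures that step 10 erases, and C9 is kept trigonal on purpose so that no stereocentre is made in the intermolecular bond formation. The step needs radical attack at C9 and not at C11, and aldol reaction of the dienolate at C8 and not at the γ-carbon C11 (both would give six-membered rings); the first is secured by the ester polarisation of the allene, the second by the kinetic α-selectivity of metal ester dienolates and by the side chain on C11.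

Step 9
Reactants: 14 ethyl 15-acetoxy-7-hydroxylabd-9(11)-en-17-oate
Product: 15 ethyl 15-acetoxy-7-hydroxylabdan-17-oate (9α-H; mixture at C7/C8)
Conditions: H2 (4 bar), PtO2 (10 mol %), EtOAc, rt
Reagents that add atoms: none
Why: Heterogeneous catalytic hydrogenation of the exocyclic trisubstituted alkene, in which the axial C20 methyl on C10 and the axial substituent on C8 both screen the β-face of C9, so hydrogen should add from the α-face and give 9α-H with the side chain equatorial as in the target.

Step 10
Reactants: 15 ethyl 15-acetoxy-7-hydroxylabdan-17-oate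
Product: 17 ethyl (5S,9R,10S,13S)-15-acetoxylabd-7-en-17-oate, via mesylate 16 (not isolated)
Conditions: MsCl, Et3N, CH2Cl2, 0 °C; then DBU, rt to 40 °C
Reagents that add atoms: none
Why: Mesylation and E1cB elimination, in which only C8–H is acidic (α to the ester), so the double bond can form only between C7 and C8 and all C7/C8 isomers converge on one conjugated ester while the non-acidic C9–H is untouched.

Step 11
Reactants: 17 ethyl (5S,9R,10S,13S)-15-acetoxylabd-7-en-17-oate
Product: 18 (5S,9R,10S,13S)-labd-7-ene-15,17-diol
Conditions: i-Bu2AlH (6 equiv), CH2Cl2, −78 to 0 °C; aq. KNaC4H4O6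
Reagents that add atoms: none
Why: i-Bu2AlH reduces the conjugated ester by 1,2-addition to the allylic alcohol and cleaves the acetate in the same operation, and no stereocentre is touched.

Step 12
Reactants: 18 (5S,9R,10S,13S)-labd-7-ene-15,17-diol
Product: 19 (5S,9R,10S,13S)-labd-7-ene-15,17-diyl diacetate (CNP0294037.1)
Conditions: Ac2O (4 equiv), pyridine, DMAP (cat.), CH2Cl2, rt
Reagents that add atoms: acetic anhydride CC(=O)OC(C)=O
Why: DMAP-catalysed acetylation of both primary alcohols should give the diacetate without affecting the trisubstituted C7=C8 bond.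

**Compound list**
1 | 2,4,4-trimethylcyclohex-2-en-1-one | CC1=CC(C)(C)CCC1=O | starting material
2 | (R)-2,4,4-trimethylcyclohex-2-en-1-ol | CC1=CC(C)(C)CC[C@H]1O | intermediate
3 | (R)-1-ethoxy-1-[(2,4,4-trimethylcyclohex-2-en-1-yl)oxy]ethene (ketene acetal, not isolated) | C=C(OCC)O[C@@H]1CCC(C)(C)C=C1C | intermediate
4 | ethyl [(1S)-2,6,6-trimethylcyclohex-2-en-1-yl]acetate | CCOC(=O)C[C@@H]1C(C)=CCCC1(C)C | intermediate
5 | [(1S)-2,6,6-trimethylcyclohex-2-en-1-yl]acetaldehyde | O=CC[C@@H]1C(C)=CCCC1(C)C | intermediate
6 | (S)-citronellol, (3S)-3,7-dimethyloct-6-en-1-ol | OCC[C@@H](C)CCC=C(C)C | starting material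
7 | (S)-citronellyl acetate | CC(=O)OCC[C@@H](C)CCC=C(C)C | intermediate
8 | (4S)-6-acetoxy-4-methylhexanoic acid | CC(=O)OCC[C@@H](C)CCC(=O)O | intermediate
9 | (4S)-6-acetoxy-4-methylhexanoyl chloride | CC(=O)OCC[C@@H](C)CCC(=O)Cl | intermediate
10 | (4S)-6-acetoxy-4-methylhex-1-en-1-one (ketene, not isolated) | CC(=O)OCC[C@@H](C)CC=C=O | intermediate
11 | ethyl (6S)-8-acetoxy-6-methylocta-2,3-dienoate (both allene axis isomers) | CC(=O)OCC[C@@H](C)CC=C=CC(=O)OCC | intermediate
12 | C10 tertiary radical derived from 5 (not isolated) | O=CC[C@@H]1[C](C)CCCC1(C)C | intermediate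
13 | ester dienolate formed by addition of 12 to C9 of 11 and reduction (iron-bound, drawn as the anion, not isolated) | CC(=O)OCC[C@@H](C)CC=C(C=C([O-])OCC)[C@@]1(C)CCCC(C)(C)[C@@H]1CC=O | intermediate
14 | ethyl 15-acetoxy-7-hydroxylabd-9(11)-en-17-oate (5α-H, 10β-CH3, 13S; C7, C8 and alkene geometry unassigned) | CC(=O)OCC[C@@H](C)CC=C1C(C(=O)OCC)C(O)C[C@H]2C(C)(C)CCC[C@]12C | intermediate
15 | ethyl 15-acetoxy-7-hydroxylabdan-17-oate (5α-H, 9α-H, 10β-CH3, 13S; C7 and C8 unassigned) | CC(=O)OCC[C@@H](C)CC[C@H]1C(C(=O)OCC)C(O)C[C@H]2C(C)(C)CCC[C@]12C | intermediate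
16 | ethyl 15-acetoxy-7-(methanesulfonyloxy)labdan-17-oate (not isolated) | CC(=O)OCC[C@@H](C)CC[C@H]1C(C(=O)OCC)C(OS(C)(=O)=O)C[C@H]2C(C)(C)CCC[C@]12C | intermediate
17 | ethyl (5S,9R,10S,13S)-15-acetoxylabd-7-en-17-oate | CC(=O)OCC[C@@H](C)CC[C@H]1C(C(=O)OCC)=CC[C@H]2C(C)(C)CCC[C@]12C | intermediate
18 | (5S,9R,10S,13S)-labd-7-ene-15,17-diol | OCC[C@@H](C)CC[C@H]1C(CO)=CC[C@H]2C(C)(C)CCC[C@]12C | intermediate
19 | (5S,9R,10S,13S)-labd-7-ene-15,17-diyl diacetate | CC(=O)OCC[C@@H](C)CC[C@H]1C(COC(C)=O)=CC[C@H]2C(C)(C)CCC[C@]12C | target

Total step count: 12. Longest linear sequence: 9 steps (steps 4 to 12, from 6).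

**Steps most likely to fail**

Step 8. The C10 radical may be quenched by hydrogen before it adds, or may add to the allene at the wrong carbon. The dienolate may also be protonated before ring closure or react through its γ-carbon. The fallback uses a known acceptor class and a different way of setting C9; it sets out from 7 and 5 and rejoins the route at 18. Cross-metathesis of 7 with crotonaldehyde (second-generation Hoveyda–Grubbs catalyst, CH2Cl2, 40 °C) should give (6S,2E)-8-acetoxy-6-methyloct-2-enal F1. The known hydrogen-atom-transfer Giese/aldol annulation of 5 with this enal (Fe(acac)3, PhSiH3, EtOH/(CH2OH)2) should give 15-acetoxy-7-hydroxylabdan-17-al F2. Dehydration (MsCl, Et3N, then DBU) should give 15-acetoxylabd-7-en-17-al F3, and i-Bu2AlH then reduces its aldehyde and acetate to diol 18. In this fallback C9 is formed in the intermolecular radical addition under weak acyclic control, so separation of the C9 epimers at the enal stage has to be accepted.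

Step 9. Facial discrimination at C9 may be poor, or the double bond may migrate into conjugation with the ester before it is reduced. The fallback replaces surface-mediated syn addition by a stepwise radical hydrogenation through hydrogen-atom transfer (Mn(dpm)3, PhSiH3, t-BuOOH, i-PrOH, rt). It sets out from 14: hydrogen adds first to C11, and the tertiary C9 radical then takes up hydrogen along the axial α trajectory, which places the side chain equatorial. It rejoins at 15 and makes no new compound (F0).

Step 2. Acid-promoted elimination of the allylic ketene acetal may compete with the sigmatropic shift at the hindered terminus next to C4, and the ring double bond may migrate under acid. The fallback is the acid-free Eschenmoser–Claisen rearrangement, which sets out from 2. Heating with N,N-dimethylacetamide dimethyl acetal (xylene, 140 °C) should give, with the same suprafacial chirality transfer, N,N-dimethyl-2-[(1S)-2,6,6-trimethylcyclohex-2-en-1-yl]acetamide F4. Reduction with Cp2Zr(H)Cl (THF, rt) then gives the aldehyde directly, so the route is rejoined at 5 and step 3 is bypassed.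

**Further compounds**
F1 | step 8 | (6S,2E)-8-acetoxy-6-methyloct-2-enal | CC(=O)OCC[C@@H](C)CC/C=C/C=O
F2 | step 8 | 15-acetoxy-7-hydroxylabdan-17-al (5α-H, 10β-CH3, 13S; C7, C8 and C9 unassigned) | CC(=O)OCC[C@@H](C)CCC1C(C=O)C(O)C[C@H]2C(C)(C)CCC[C@]12C
F3 | step 8 | (5S,9R,10S,13S)-15-acetoxylabd-7-en-17-al | CC(=O)OCC[C@@H](C)CC[C@H]1C(C=O)=CC[C@H]2C(C)(C)CCC[C@]12C
F0 | step 9 | none | none
F4 | step 2 | N,N-dimethyl-2-[(1S)-2,6,6-trimethylcyclohex-2-en-1-yl]acetamide | CN(C)C(=O)C[C@@H]1C(C)=CCCC1(C)C
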